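**Plan**
- Retrosynthetic cuts: the two prenyl C=C bonds go back to allyl groups (cross-metathesis); the C6–allyl and C8–allyl bonds go back to the O5 and O7 allyl ethers (double Claisen); O1–C8a and C4–C4a are then cut together (aryne annulation). This leaves a 3,5-bis(allyloxy)aryne and a C2–C3–C4 silyloxy-ester chain that carries ring B.
- Enabling feature: in ring A the neighbouring carbons C8a and C4a bear O1 and the C4 carbonyl carbon, and C4a is flanked by the C5 oxygen. This is the pattern left when an alkoxide adds to a 3-alkoxyaryne and the resulting aryl anion is acylated.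
- Forward order: rings A and B are bought (phloroglucinol, 3',5'-dihydroxyacetophenone). Ring C is the only ring made, in step 9. The allyl ethers carried through the aryne step then move to C6 and C8 and are turned into prenyl groups, and MOM removal ends the route.
- Stereochemistry: C2 (S) is the only stereocentre. It is set by asymmetric transfer hydrogenation of a beta-keto ester (step 7), and its C–O bond is not broken afterwards.

Key step: step 9

Assumption: the SMILES is read as the (2S)-flavanone; flavanone numbering is used (ring A the phloroglucinol ring, ring C the pyranone, ring B the aryl group on C2).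

**Route**

Step 1
Reactants: 1 phloroglucinol (benzene-1,3,5-triol)
Product: 2 3,5-bis(allyloxy)phenol
Conditions: allyl bromide (2.0 equiv), K2CO3, DMF, 0 °C to rt
Reagents that add atoms: allyl bromide, C=CCBr
Why: Williamson etherification with two equivalents of halide should give the bis-ether as the main statistical product, separable by chromatography from the mono- and tris-ethers, which can be recycled or discarded at this commodity stage.

Step 2
Reactants: 2 3,5-bis(allyloxy)phenol
Product: 3 3,5-bis(allyloxy)-2-bromophenol
Conditions: NBS (1.0 equiv), CH2Cl2, −78 °C to rt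
Reagents that add atoms: N-bromosuccinimide, O=C1CCC(=O)N1Br
Why: Electrophilic aromatic bromination of a 3,5-dialkoxyphenol with NBS in a non-polar solvent at low temperature is expected to go to one of the two equivalent positions ortho to the free hydroxyl, the ring being far more reactive than the allyl alkenes, with any para isomer removed by chromatography.

Step 3
Reactants: 3 3,5-bis(allyloxy)-2-bromophenol
Product: 4 [3,5-bis(allyloxy)-2-bromophenoxy]trimethylsilane
Conditions: HMDS, THF, 65 °C; evaporate
Reagents that add atoms: hexamethyldisilazane, C[Si](C)(C)N[Si](C)(C)C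
Why: O-silylation of a phenol with hexamethyldisilazane releases only ammonia, so the moisture-sensitive silyl ether should be obtained by simple evaporation.

Step 4
Reactants: 4 [3,5-bis(allyloxy)-2-bromophenoxy]trimethylsilane
Product: 7 3,5-bis(allyloxy)-2-(trimethylsilyl)phenyl trifluoromethanesulfonate, via aryllithium 5 (not isolated), via lithium 2-silylphenoxide 6 (not isolated)
Conditions: n-BuLi, THF, −78 °C; then Tf2O, −78 °C to rt
Reagents that add atoms: trifluoromethanesulfonic anhydride, O=S(=O)(OS(=O)(=O)C(F)(F)F)C(F)(F)F
Why: Bromine–lithium exchange followed by 1,3 O-to-C silyl migration (retro-Brook rearrangement) and O-triflation of the resulting phenoxide is the standard entry to ortho-silylaryl triflates, and at −78 °C the exchange should be much faster than any attack of butyllithium on the allyl ethers.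

Step 5
Reactants: 8 1-(3,5-dihydroxyphenyl)ethan-1-one (3',5'-dihydroxyacetophenone)
Product: 9 1-[3,5-bis(methoxymethoxy)phenyl]ethan-1-one
Conditions: MOMCl, i-Pr2NEt, CH2Cl2, 0 °C to rt
Reagents that add atoms: chloromethyl methyl ether, COCCl
Why: Alkylation of both phenols with chloromethyl methyl ether and a hindered amine base (MOM protection) gives acetal ethers that are stable to base, fluoride, hydride transfer and metathesis and come off under mild acid.

Step 6
Reactants: 9 1-[3,5-bis(methoxymethoxy)phenyl]ethan-1-one
Product: 10 methyl 3-[3,5-bis(methoxymethoxy)phenyl]-3-oxopropanoate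
Conditions: NaH, (MeO)2CO, THF, reflux; then AcOH
Reagents that add atoms: dimethyl carbonate, COC(=O)OC
Why: Crossed Claisen condensation of the methyl ketone enolate with dimethyl carbonate is driven to completion by deprotonation of the beta-keto ester formed.

Step 7
Reactants: 10 methyl 3-[3,5-bis(methoxymethoxy)phenyl]-3-oxopropanoate
Product: 11 methyl (S)-3-[3,5-bis(methoxymethoxy)phenyl]-3-hydroxypropanoate
Conditions: RuCl[(S,S)-TsDPEN](p-cymene) (1 mol %), HCO2H/Et3N (5:2), DMF, 40 °C
Reagents that add atoms: none
Why: Noyori asymmetric transfer hydrogenation of an aryl ketone with the (S,S)-TsDPEN ruthenium catalyst delivers hydride to the face that gives the S benzylic carbinol (aryl group held against the cymene ligand, as for acetophenone-type substrates), and the amine-buffered formic acid medium should leave the MOM ethers and the ester intact.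

Step 8
Reactants: 11 methyl (S)-3-[3,5-bis(methoxymethoxy)phenyl]-3-hydroxypropanoate
Product: 12 methyl (S)-3-[3,5-bis(methoxymethoxy)phenyl]-3-[(trimethylsilyl)oxy]propanoate
Conditions: TMSCl, Et3N, CH2Cl2, 0 °C; non-aqueous work-up (pentane, filtration)
Reagents that add atoms: chlorotrimethylsilane, C[Si](C)(C)Cl
Why: O-silylation of the secondary alcohol masks the only O–H proton of the annulation partner without touching the stereocentre, so that the alkoxide can later be released by fluoride under aprotic conditions.

Step 9
Reactants: 7 3,5-bis(allyloxy)-2-(trimethylsilyl)phenyl trifluoromethanesulfonate; 12 methyl (S)-3-[3,5-bis(methoxymethoxy)phenyl]-3-[(trimethylsilyl)oxy]propanoate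
Product: 15 (S)-5,7-bis(allyloxy)-2-[3,5-bis(methoxymethoxy)phenyl]chroman-4-one, via 3,5-bis(allyloxy)benzyne 13 (not isolated), via caesium alkoxide 14 (not isolated)
Conditions: 7 (1.3 equiv), CsF (3 equiv), THF, 65 °C
Reagents that add atoms: none
Why: Proposed new method: fluoride removes the aryl silyl group of 7 and triflate departs to give aryne 13, while fluoride (and then the methoxide released in each turnover) desilylates 12 to alkoxide 14, which adds through oxygen to the aryne carbon remote from the neighbouring allyloxy group (the future C8a), after which the aryl anion formed at the future C4a attacks the methyl ester to make C4–C4a and expel methoxide. The closest known reaction type is the fluoride-triggered coupling–cyclisation of ortho-silylaryl triflates with salicylate or anthranilate esters to xanthones and acridones (heteroatom addition to the aryne followed by intramolecular acyl substitution), the new element being an aliphatic secondary alkoxide whose ester carries enolisable alpha-hydrogens. Ring C closes by 6-exo-trig acyl substitution of the aryl anion on the ester carbonyl. No stereocentre is created, and because the C2–O bond made in step 7 is never broken the S configuration is carried into the flavanone unchanged. The step needs O-attack at the aryne carbon distal to the C5 oxygen, which the inductive stabilisation of the anion next to that allyloxy group and the unhindered distal carbon secure, and it needs acyl transfer to outrun protonation of the aryl anion, which the silyl-masked hydroxyl (no O–H or HF in the flask), the non-acidic solvent and the six-membered transition state favour. Methoxide is drained as methoxytrimethylsilane by silyl transfer from 12, which should keep the medium weakly basic and protect the product from ring opening to the chalcone.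

Step 10
Reactants: 15 (S)-5,7-bis(allyloxy)-2-[3,5-bis(methoxymethoxy)phenyl]chroman-4-one
Product: 17 (S)-6,8-diallyl-5,7-dihydroxy-2-[3,5-bis(methoxymethoxy)phenyl]chroman-4-one, via 6-allyl 7-allyl ether 16 (not isolated)
Conditions: Eu(fod)3 (fod = 6,6,7,7,8,8,8-heptafluoro-2,2-dimethyloctane-3,5-dionate, 10 mol %), degassed 1,2-dichlorobenzene, 110 °C then 180 °C (sealed tube)
Reagents that add atoms: none
Why: In this double aromatic Claisen rearrangement the C5 allyl ether, activated by chelation of europium between O5 and the C4 carbonyl, should shift to C6 first and the C7 allyl ether then has only C8 free, while any other order (C7 to C6, then para Claisen–Cope of the C5 ether to C8) converges on the same 6,8-diallyl ring A, and the absence of base guards C2 against ring opening.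

Step 11
Reactants: 17 (S)-6,8-diallyl-5,7-dihydroxy-2-[3,5-bis(methoxymethoxy)phenyl]chroman-4-one
Product: 18 (S)-5,7-dihydroxy-2-[3,5-bis(methoxymethoxy)phenyl]-6,8-bis(3-methylbut-2-en-1-yl)chroman-4-one
Conditions: 2-methylbut-2-ene (large excess), second-generation Grubbs catalyst RuCl2(=CHPh)(PCy3)(H2IMes) (5 mol %), CH2Cl2, 40 °C (sealed)
Reagents that add atoms: 2-methylbut-2-ene, CC=C(C)C
Why: Olefin cross-metathesis of terminal allylarenes with excess 2-methylbut-2-ene converts each allyl group into a prenyl group with loss of propene, tolerates free phenols and acetal ethers, and the trisubstituted products do not re-enter the cycle.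

Step 12
Reactants: 18 (S)-5,7-dihydroxy-2-[3,5-bis(methoxymethoxy)phenyl]-6,8-bis(3-methylbut-2-en-1-yl)chroman-4-one
Product: 19 (S)-2-(3,5-dihydroxyphenyl)-5,7-dihydroxy-6,8-bis(3-methylbut-2-en-1-yl)chroman-4-one (CID26213315)
Conditions: 3 M HCl in MeOH, 0 °C to rt
Reagents that add atoms: none
Why: Acid-catalysed acetal exchange with methanol (MOM ether cleavage) frees the two ring B phenols under conditions mild enough that the prenyl groups should not cyclise onto the neighbouring phenols and C2 should not epimerise.

**Compound list**
1 | phloroglucinol (benzene-1,3,5-triol) | Oc1cc(O)cc(O)c1 | starting material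
2 | 3,5-bis(allyloxy)phenol | C=CCOc1cc(O)cc(OCC=C)c1 | intermediate
3 | 3,5-bis(allyloxy)-2-bromophenol | C=CCOc1cc(O)c(Br)c(OCC=C)c1 | intermediate
4 | [3,5-bis(allyloxy)-2-bromophenoxy]trimethylsilane | C=CCOc1cc(O[Si](C)(C)C)c(Br)c(OCC=C)c1 | intermediate
5 | [2,4-bis(allyloxy)-6-(trimethylsilyloxy)phenyl]lithium (aryllithium, not isolated) | C=CCOc1cc(O[Si](C)(C)C)c([Li])c(OCC=C)c1 | intermediate
6 | lithium 3,5-bis(allyloxy)-2-(trimethylsilyl)phenoxide (not isolated) | C=CCOc1cc([O-])c([Si](C)(C)C)c(OCC=C)c1.[Li+] | intermediate
7 | 3,5-bis(allyloxy)-2-(trimethylsilyl)phenyl trifluoromethanesulfonate | C=CCOc1cc(OS(=O)(=O)C(F)(F)F)c([Si](C)(C)C)c(OCC=C)c1 | intermediate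
8 | 1-(3,5-dihydroxyphenyl)ethan-1-one | CC(=O)c1cc(O)cc(O)c1 | starting material
9 | 1-[3,5-bis(methoxymethoxy)phenyl]ethan-1-one | CC(=O)c1cc(OCOC)cc(OCOC)c1 | intermediate
10 | methyl 3-[3,5-bis(methoxymethoxy)phenyl]-3-oxopropanoate | COC(=O)CC(=O)c1cc(OCOC)cc(OCOC)c1 | intermediate
11 | methyl (S)-3-[3,5-bis(methoxymethoxy)phenyl]-3-hydroxypropanoate | COC(=O)C[C@@H](c1cc(OCOC)cc(OCOC)c1)O | intermediate
12 | methyl (S)-3-[3,5-bis(methoxymethoxy)phenyl]-3-[(trimethylsilyl)oxy]propanoate | COC(=O)C[C@@H](c1cc(OCOC)cc(OCOC)c1)O[Si](C)(C)C | intermediate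
13 | 3,5-bis(allyloxy)benzyne (not isolated) | C=CCOC1=CC(OCC=C)=CC#C1 | intermediate
14 | caesium (S)-1-[3,5-bis(methoxymethoxy)phenyl]-3-methoxy-3-oxopropan-1-olate (not isolated) | COC(=O)C[C@@H](c1cc(OCOC)cc(OCOC)c1)[O-].[Cs+] | intermediate
15 | (S)-5,7-bis(allyloxy)-2-[3,5-bis(methoxymethoxy)phenyl]chroman-4-one | O=C1C[C@@H](c2cc(OCOC)cc(OCOC)c2)Oc2cc(OCC=C)cc(OCC=C)c21 | intermediate
16 | (S)-6-allyl-7-(allyloxy)-5-hydroxy-2-[3,5-bis(methoxymethoxy)phenyl]chroman-4-one (not isolated) | O=C1C[C@@H](c2cc(OCOC)cc(OCOC)c2)Oc2cc(OCC=C)c(CC=C)c(O)c21 | intermediate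
17 | (S)-6,8-diallyl-5,7-dihydroxy-2-[3,5-bis(methoxymethoxy)phenyl]chroman-4-one | O=C1C[C@@H](c2cc(OCOC)cc(OCOC)c2)Oc2c(CC=C)c(O)c(CC=C)c(O)c21 | intermediate
18 | (S)-5,7-dihydroxy-2-[3,5-bis(methoxymethoxy)phenyl]-6,8-bis(3-methylbut-2-en-1-yl)chroman-4-one | CC(C)=CCc1c(O)c(CC=C(C)C)c2c(c1O)C(=O)C[C@@H](c1cc(OCOC)cc(OCOC)c1)O2 | intermediate
19 | (S)-2-(3,5-dihydroxyphenyl)-5,7-dihydroxy-6,8-bis(3-methylbut-2-en-1-yl)chroman-4-one | CC(C)=CCc1c(O)c(CC=C(C)C)c2c(c1O)C(=O)C[C@@H](c1cc(O)cc(O)c1)O2 | target

**Step count and risks**
Total steps: 12. Longest linear sequence: 8 (steps 1–4 or steps 5–8, then steps 9–12).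

Steps most likely to fail:

1. Step 9 (the proposed new method).
   - What may go wrong: the C4a aryl anion may be protonated before it acylates (by a 1,5-proton shift from the ester alpha-carbon or by adventitious water), leaving an uncyclised aryl ether. The alkoxide may undergo retro-aldol cleavage or beta-elimination. Residual base may open ring C of the product and erode the configuration at C2.
   - Fallback in known chemistry, setting out from 10 (with bromophenol 3 as partner) and returning at 15: transfer hydrogenation of 10 with the enantiomeric catalyst RuCl[(R,R)-TsDPEN](p-cymene) would give methyl (R)-3-[3,5-bis(methoxymethoxy)phenyl]-3-hydroxypropanoate F1. Aminolysis with MeNH(OMe)·HCl and i-PrMgCl in THF would give (R)-3-[3,5-bis(methoxymethoxy)phenyl]-3-hydroxy-N-methoxy-N-methylpropanamide F2. Mitsunobu etherification with 3 (PPh3, DIAD, THF, 0 °C) would invert the carbinol centre and give (S)-3-[3,5-bis(allyloxy)-2-bromophenoxy]-3-[3,5-bis(methoxymethoxy)phenyl]-N-methoxy-N-methylpropanamide F3. Bromine–lithium exchange (n-BuLi, THF, −78 °C) and Parham cyclisation of the aryllithium onto the Weinreb amide would then close ring C and give 15 after work-up.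

2. Step 10.
   - What may go wrong: at 180 °C ring C may open reversibly to the chalcone, with loss of configuration at C2. The second rearrangement may stall. The ortho-allylphenols may cyclise to dihydrobenzofurans.
   - Fallback that avoids high temperature, setting out from 15 and returning at 18: deallylation with Pd(PPh3)4 and morpholine in THF at rt would give (S)-5,7-dihydroxy-2-[3,5-bis(methoxymethoxy)phenyl]chroman-4-one F4. Iodination of the phloroglucinol ring with N-iodosuccinimide (2.1 equiv, DMF, 0 °C) would give (S)-5,7-dihydroxy-6,8-diiodo-2-[3,5-bis(methoxymethoxy)phenyl]chroman-4-one F5. Double Stille coupling with tributyl(3-methylbut-2-en-1-yl)stannane (Pd2(dba)3, tri(2-furyl)phosphine, DMF, 60 °C) would then deliver 18.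

3. Step 12.
   - What may go wrong: acid may cyclise a prenyl group onto the neighbouring C5 or C7 phenol (chroman formation), or promote epimerisation at C2 during acetal cleavage.
   - Fallback that reverses the order of the last two operations, setting out from 17 and returning at 19: MOM removal at the diallyl stage (3 M HCl in MeOH, rt), where the allyl groups are far less prone to acid cyclisation, would give (S)-6,8-diallyl-2-(3,5-dihydroxyphenyl)-5,7-dihydroxychroman-4-one F6. Cross-metathesis with excess 2-methylbut-2-ene (second-generation Grubbs catalyst, THF/CH2Cl2, 40 °C) would then give 19 directly, without acid ever meeting a prenyl group.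

**Further compounds**
F1 | step 9 | methyl (R)-3-[3,5-bis(methoxymethoxy)phenyl]-3-hydroxypropanoate | COC(=O)C[C@H](c1cc(OCOC)cc(OCOC)c1)O
F2 | step 9 | (R)-3-[3,5-bis(methoxymethoxy)phenyl]-3-hydroxy-N-methoxy-N-methylpropanamide | CON(C)C(=O)C[C@H](c1cc(OCOC)cc(OCOC)c1)O
F3 | step 9 | (S)-3-[3,5-bis(allyloxy)-2-bromophenoxy]-3-[3,5-bis(methoxymethoxy)phenyl]-N-methoxy-N-methylpropanamide | CON(C)C(=O)C[C@@H](c1cc(OCOC)cc(OCOC)c1)Oc1cc(OCC=C)cc(OCC=C)c1Br
F4 | step 10 | (S)-5,7-dihydroxy-2-[3,5-bis(methoxymethoxy)phenyl]chroman-4-one | O=C1C[C@@H](c2cc(OCOC)cc(OCOC)c2)Oc2cc(O)cc(O)c21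
F5 | step 10 | (S)-5,7-dihydroxy-6,8-diiodo-2-[3,5-bis(methoxymethoxy)phenyl]chroman-4-one | O=C1C[C@@H](c2cc(OCOC)cc(OCOC)c2)Oc2c(I)c(O)c(I)c(O)c21
F6 | step 12 | (S)-6,8-diallyl-2-(3,5-dihydroxyphenyl)-5,7-dihydroxychroman-4-one | O=C1C[C@@H](c2cc(O)cc(O)c2)Oc2c(CC=C)c(O)c(CC=C)c(O)c21
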